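Which set-up leaves the most L at the asked time, when the same charges go in by different routes?

| flask | D | E | remark | time |
|---|---|---|---|---|
| violet | 0.34 M | 0.408 M | run made earlier |  |
| amber | 0.17 M | 0.408 M | run made earlier |  |
| green | 0.68 M | 0.408 M | run made earlier |  |
| east | 0.34 M | 0.408 M | everything together in a closed stirred flask, run for 15 min | 15 min |
| north | 0.34 M | 0.408 M (fed, over 12.0 min) | all but E at the start; E goes in evenly over 12.0 min, the run ends at 15 min | 15 min |
| south-west | 0.34 M | 0.408 M | a single well-mixed tank run continuously and read at steady state, 15 min in it on average |  |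
| north-west | 0.34 M (fed, over 12.0 min) | 0.408 M | all but D at the start; D goes in evenly over 12.0 min, the run ends at 15 min | 15 min |

| run | time / min | L / % | D / % |
|---|---|---|---|
| violet | 1.00 | 1.1 | 81.5 |
| violet | 3.00 | 5.0 | 58.4 |
| violet | 5.00 | 11.0 | 45.0 |
| violet | 8.00 | 16.9 | 30.9 |
| violet | 12.0 | 21.9 | 19.8 |
| violet | 15.0 | 24.9 | 15.0 |
| amber | 1.00 | 1.5 | 81.5 |
| amber | 3.00 | 6.5 | 57.8 |
| amber | 5.00 | 11.5 | 44.0 |
| amber | 8.00 | 18.1 | 30.0 |
| amber | 12.0 | 23.8 | 19.1 |
| amber | 15.0 | 26.6 | 13.0 |
| green | 2.50 | 4.2 | 63.6 |
| green | 5.00 | 9.8 | 45.8 |
| green | 8.00 | 14.5 | 33.3 |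
| green | 10.0 | 16.4 | 28.2 |
| green | 12.0 | 17.6 | 24.2 |
| green | 15.0 | 19.8 | 19.7 |

(standard deviation of a reading: 0.3 percentage points)

- the set-up with the highest amount of L at the outlet or at the end, in percent of the D put in ("none" if the first two lie within 2 percentage points) (east / north / south-west / north-west / none)
- amount of L at the outlet or at the end, in percent of the D put in, east
- amount of L at the outlet or at the end, in percent of the D put in, north
- amount of L at the outlet or at the end, in percent of the D put in, south-west
- amount of L at the outlet or at the end, in percent of the D put in, north-west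

- the stated concentrations are those of everything mixed, before any reaction; amounts are the same in each set-up
- the numbers in the tables scatter with a standard deviation of 0.3 percentage points
- the feed brings no volume worth counting
- the earlier runs were made in a closed, stirred flask

Amber, violet and green hold E fixed and raise D, and L at the last reading falls from 26.6% through 24.9% to 19.8%. The number to carry is therefore ρ, the time-averaged amount of D put in over that of E put in, taken relative to violet. From violet to green ρ doubles, which gives, from those two scattered readings, the fall exponent, an apparent order of the L yield in ρ: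

n = ln(L violet / L green) / ln(ρ green) = 0.331

East repeats violet, at 24.9%. A species fed evenly stands, on time average, at a fed share of θ = 0.600 of its charge, so north has ρ = 1.67, assuming that E counts through the same ratio, which these runs never tested:

L north = L violet × ρ^(−n) = 21.0%

By this reckoning east leads north by 3.9 percentage points, more than the margin. One number is not enough, though. Applied to amber, n gives 31.3%, but amber read 26.6%, so the rule is not used below violet's ratio. North-west, with ρ = 0.600, lies below that ratio and is instead read off violet at the mean age of its D, 9.00 min, which gives about 18.1%. South-west has ρ of one, and ρ is blind to the spread of ages, so it stays open here.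

The forecast gave east as best, with 25% for east, 18% for north, 18% for south-west and 20.5% for north-west, placing north-west above north, the reverse of the order reckoned here, and it added: “The role of E is untested, so these are loose estimates.”

The flask gives 24.6% in east, 20.4% in north, 18.0% in south-west and 17.6% in north-west, so the best is east.

    D ⇌ Q (K = 0.850, k = 0.00270 s⁻¹)
    E + Q → L (k = 0.00670 M⁻¹ s⁻¹)
    D + E → G (k = 0.00230 M⁻¹ s⁻¹)
    Q → Z (k = 0.00210 s⁻¹)
    Z → J (k = 5.70 × 10⁻⁴ s⁻¹)
    G → X (k = 4.50 × 10⁻⁴ s⁻¹)

With n = 0.331, north was reckoned 0.60 points above what it gives. A neighbour of east charged with 0.85 M of D has ρ = 2.50, past green, so the same line gives 18.4% of L, and that flask holds 17.7%.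

(The numbers in the tables are calculated on assumed constants; scatter was added.)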